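A small charge of protic impurity, 0.0420 M, stands in this flask as it did in the delta run, so I set it aside at first and ask how far the exchange has run. Incoming ligand turns starting complex into complex with one exchanged, and that into complex with two exchanged, so the wanted complex can rise and then fall.

| flask | starting complex | incoming ligand | protic impurity | remark | time |
|---|---|---|---|---|---|
| delta | 0.56 M | 3 equiv | 0.042 M | run made earlier |  |
| flask | 0.84 M | 3.00 equiv | 0.0420 M |  | 12 h |

delta run (percent of the starting complex charged)

| time / h | complex with one exchanged / % |
|---|---|
| 1.00 | 9.2 |
| 2.00 | 16.1 |
| 3.00 | 22.2 |
| 5.00 | 28.8 |
| 8.00 | 35.2 |
| 15.0 | 36.4 |

(each reading ± 0.5 percentage points)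

- percent here means starting complex units held: one idle adduct counts as two
- what is said of complex with one exchanged includes idle adduct
- what may be going on: starting complex + incoming ligand <-> leaving ligand + complex with one exchanged; complex with one exchanged + incoming ligand <-> leaving ligand + complex with two exchanged; protic impurity + starting complex -> quenched substrate; starting complex + complex with one exchanged <-> idle adduct; complex with one exchanged <-> isomer of the product
- in an amount of complex with one exchanged, one idle adduct counts as one complex with one exchanged
- no earlier run changes the charge of incoming ligand; that part of a forecast is a guess

* equivalents of incoming ligand to starting complex, everything else as given, that leave most complex with one exchanged at 12 h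
* the amount of complex with one exchanged then, in percent of the starting complex charged
* the amount of complex with one exchanged with the amounts as given

Read as the loss of starting complex, the first delta reading gives a pseudo-first-order half-life of about 7.53 h. Scaled to the flask's higher ligand concentration, it becomes 5.02 h. The flask therefore reaches 2.39: this is N, the count of half-lives, time over half-life. With the same equivalents of incoming ligand, it marks how far along the curve a flask stands.

The delta run climbs from 35.2% at N = 1.06 to 36.4% at N = 1.99, so it is flattening. The flask lies beyond that last reading, which makes my figure an extrapolation.

One number is not quite enough, since the impurity is 5.00% of the starting complex here against 7.50% there. I commit to slightly above 36.4%. If I take that last reading as near the top of the curve, matching N to it asks for 2.50 equiv, a guess, because no run changes that charge.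

The forecast gives 36.5%, and 38% at 2.2 equiv, a lower charge than mine. Its clock is the same as mine: “12 h there corresponds to about 18 h of the delta run”.

The simulation gives 36.6%, and 37.8% at 2.34 equiv, below my charge.

    starting complex + incoming ligand ⇌ leaving ligand + complex with one exchanged (K = 2.80, k = 0.0620 /M/h)
    complex with one exchanged + incoming ligand ⇌ leaving ligand + complex with two exchanged (K = 24.0, k = 0.0540 /M/h)
    protic impurity + starting complex → quenched substrate (k = 0.810 /M/h)
    starting complex + complex with one exchanged ⇌ idle adduct, settled at all times (K = 1.60 /M)
    complex with one exchanged ⇌ isomer of the product (K = 0.460, k = 0.00430 /h)

At N = 2.39 the flask holds 36.6% of complex with one exchanged. Moved in time alone, its answer has shifted by 5 points at 16.9 h, which is N = 3.37. Left until 30 h, the same flask counts N = 5.98 and holds 19.8% of complex with one exchanged.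

(The readings were computed for an exercise.)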